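**Retrosynthetic overview**

1. Target 14 ⇐ 2,11-diketone 13 by two Felkin–Anh hydride additions (C2 and C11).
2. Ring C (oxolane) ⇐ transannular oxa-Michael addition of C7–OH to the C3=C4–C2=O enone; the C7–OH/C8=C19 unit ⇐ (7R,8R)-epoxide.
3. Ring B (ε-lactone) ⇐ C16 carboxylic acid opening the (11R,12R)-epoxide at C12 with inversion; the acid ⇐ allylic oxidation of the isopropenyl methyl.
4. Ring A (14-membered carbocycle) ⇐ head-to-tail acylium–olefin (ene-type) cyclisation of all-E-geranylgeranoyl chloride, forming C1–C2, the bond the cembrane cyclase makes.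
5. Ring order A → B → C; absolute configuration comes from one Shi double epoxidation.

Assumption: cembrane numbering is used (C1 carries the C15/C16/C17 unit; methyls C18, C19, C20 sit on C4, C8, C12; target = 1R,2S,4S,7R,11S,12S), and all-E-geranylgeraniol is taken as the commercial feedstock.

**Step 1**
Reactants: 1 (2E,6E,10E)-geranylgeraniol
Product: 3 (2E,6E,10E)-geranylgeranic acid, via geranylgeranial 2 (not isolated)
Conditions: 2,2,6,6-tetramethylpiperidin-1-oxyl (TEMPO, 10 mol %), PhI(OAc)2, CH2Cl2, rt; then t-BuOH/H2O, 2-methyl-2-butene, NaClO2, NaH2PO4, 0 °C → rt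
Reagents that add atoms: sodium chlorite NaClO2, [Na+].[O-]Cl=O
Why: TEMPO/PhI(OAc)2 oxidation of the allylic alcohol to the E-enal and Pinnick oxidation in the same flask give the acid without E/Z scrambling or attack on the trisubstituted alkenes (2-methyl-2-butene traps HOCl); no stereocentre is formed.

**Step 2**
Reactants: 3 (2E,6E,10E)-geranylgeranic acid
Product: 5 rac-(3E,7E,11E)-cembra-3,7,11,15(17)-tetraen-2-one, via geranylgeranoyl chloride 4 (not isolated)
Conditions: (COCl)2, CH2Cl2, 0 °C → rt, evaporate; slow addition to EtAlCl2 (2 equiv), CH2Cl2 (3 mM), −78 → −40 °C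
Reagents that add atoms: none
Why: Proposed new method: the SnCl4-promoted cyclisation of this acid chloride is a known way to close the cembrane ring between C1 and C2 (acylium attack on the terminal alkene; 6- and 10-ring closure are excluded by the 2E geometry and strain), but it traps the C15 cation as a β-chloro ketone that base would only eliminate into conjugation; with an alkylaluminium dichloride, as in the ene-type aliphatic Friedel–Crafts acylation of trisubstituted alkenes, the cation should instead lose a methyl proton to the acyl oxygen while EtAlCl2 removes HCl as ethane, giving the non-conjugated isopropenyl ketone directly, racemic at C1.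

**Step 3**
Reactants: 5 rac-(3E,7E,11E)-cembra-3,7,11,15(17)-tetraen-2-one
Product: 6 (1R,7R,8R,11R,12R,3E)-7,8:11,12-diepoxycembra-3,15(17)-dien-2-one
Conditions: 1,2:4,5-di-O-isopropylidene-β-D-erythro-2,3-hexodiulo-2,6-pyranose (Shi ketone, 0.6 equiv), KHSO5 (as 2KHSO5·KHSO4·K2SO4, 2.6 equiv), K2CO3, Bu4NHSO4, MeCN–CH2(OMe)2/aq. Na2B4O7 buffer, −10 → 0 °C; chromatography
Reagents that add atoms: potassium peroxymonosulfate KHSO5, [K+].[O-]S(=O)(=O)OO
Why: Shi asymmetric epoxidation: the dioxirane attacks only the two electron-rich trisubstituted E-alkenes (enone and 1,1-disubstituted isopropenyl alkene are far slower) with catalyst-controlled (R,R) sense at both, which fixes 7R (kept to the end), 8R, 11R and 12R and converts the racemate into two enantiopure C1 epimers; 6 is isolated by chromatography and its (1S) epimer is removed and not carried on (the macrocyclisation cannot set C1, so at most half of the material is used).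

**Step 4**
Reactants: 6 (1R,7R,8R,11R,12R,3E)-7,8:11,12-diepoxycembra-3,15(17)-dien-2-one
Product: 8 (1R,7R,8R,11R,12R,3E)-7,8:11,12-diepoxy-2-oxocembra-3,15(17)-dien-16-al, via C16 allylic alcohol 7 (not isolated)
Conditions: SeO2 (0.5 equiv), t-BuOOH (3 equiv), CH2Cl2, rt; then MnO2 (excess), rt
Reagents that add atoms: selenium dioxide, O=[Se]=O (catalytic oxygen carrier); tert-butyl hydroperoxide, CC(C)(C)OO (terminal oxygen source)
Why: SeO2/t-BuOOH allylic oxidation (ene reaction then [2,3]-shift) followed by MnO2 oxidation: with both trisubstituted alkenes masked as epoxides and the enone alkene deactivated, the isopropenyl group is the only electron-rich alkene left, its methyl is oxidised in preference to the C1 methine (which is also α to the ketone), and MnO2 takes the 2-substituted allyl alcohol to the enal without base, so C1 is not epimerised.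

**Step 5**
Reactants: 8 (1R,7R,8R,11R,12R,3E)-7,8:11,12-diepoxy-2-oxocembra-3,15(17)-dien-16-al
Product: 11 (1R,7R,8R,12S,3E)-7,8-epoxy-2,11-dioxocembra-3,15(17)-dien-16,12-olide, via epoxy acid 9 (not isolated), via hydroxy lactone 10 (not isolated)
Conditions: NaClO2, NaH2PO4, 2-methyl-2-butene, t-BuOH/H2O, 0 °C; extract; then Dess–Martin periodinane (3 equiv), CH2Cl2 (2 mM), rt
Reagents that add atoms: sodium chlorite NaClO2, [Na+].[O-]Cl=O
Why: Pinnick oxidation followed by biomimetic epoxide-opening lactonisation: the α-substituted acrylic acid, activating the epoxide with its own proton, attacks the neighbouring trisubstituted epoxide at its tertiary carbon C12 with inversion (7-exo; sets 12S and closes ring B), and the Dess–Martin periodinane already present oxidises the liberated C11–OH (11R, the wrong configuration in any case) to the ketone before it can attack the 7,8-epoxide transannularly.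

**Step 6**
Reactants: 11 (1R,7R,8R,12S,3E)-7,8-epoxy-2,11-dioxocembra-3,15(17)-dien-16,12-olide
Product: 13 (1R,4S,7R,12S)-4,7-epoxy-2,11-dioxocembra-8(19),15(17)-dien-16,12-olide, via C7 allylic alcohol 12 (not isolated)
Conditions: Cp2TiCl (3 equiv, from Cp2TiCl2 and Mn powder), THF, rt; dilute aq. HCl work-up; then (+)-camphor-10-sulfonic acid (10 mol %), CH2Cl2, 0 °C
Reagents that add atoms: none
Why: Nugent–RajanBabu epoxide opening then oxa-Michael addition: Cp2TiCl (trivalent titanium) cleaves the C8–O bond homolytically to the tertiary radical, a second Cp2TiCl removes a hydrogen atom from the unhindered C19 methyl to leave the exocyclic alkene and the untouched (7R)-carbinol, and acid then closes ring C by reversible 5-exo addition of C7–OH to C4 of the enone, where only the cis-2,5-bridged oxolane (4S) fits across the macrocycle.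

**Step 7**
Reactants: 13 (1R,4S,7R,12S)-4,7-epoxy-2,11-dioxocembra-8(19),15(17)-dien-16,12-olide
Product: 14 (1R,2S,4S,7R,11S,12S)-4,7-epoxy-2,11-dihydroxycembra-8(19),15(17)-dien-16,12-olide (target)
Conditions: NaBH4, CeCl3·7H2O, MeOH/CH2Cl2, −78 °C
Reagents that add atoms: none
Why: Luche reduction: CeCl3-assisted borohydride adds 1,2 to both ketones without touching the α-methylene lactone, and Felkin–Anh attack anti to the C1–C15 bond at C2 and anti to the C12–O(acyl) bond at C11 gives the 2S and 11S alcohols (C11 thereby ends inverted relative to the epoxide-derived alcohol of 10).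

**Compound list**

1 | (2E,6E,10E)-geranylgeraniol | CC(C)=CCC/C(C)=C/CC/C(C)=C/CC/C(C)=C/CO | starting material
2 | (2E,6E,10E)-geranylgeranial | CC(C)=CCC/C(C)=C/CC/C(C)=C/CC/C(C)=C/C=O | intermediate
3 | (2E,6E,10E)-geranylgeranic acid | CC(C)=CCC/C(C)=C/CC/C(C)=C/CC/C(C)=C/C(O)=O | intermediate
4 | (2E,6E,10E)-geranylgeranoyl chloride | CC(C)=CCC/C(C)=C/CC/C(C)=C/CC/C(C)=C/C(Cl)=O | intermediate
5 | rac-(3E,7E,11E)-cembra-3,7,11,15(17)-tetraen-2-one (14-membered ring, isopropenyl on C1, ketone C2) | CC(=C)C1CC/C(C)=C/CC/C(C)=C/CC/C(C)=C/C1=O | intermediate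
6 | (1R,7R,8R,11R,12R,3E)-7,8:11,12-diepoxycembra-3,15(17)-dien-2-one | CC(=C)[C@H]1CC[C@@]2(C)O[C@@H]2CC[C@@]3(C)O[C@@H]3CC/C(C)=C/C1=O | intermediate
7 | (1R,7R,8R,11R,12R,3E)-7,8:11,12-diepoxy-16-hydroxycembra-3,15(17)-dien-2-one | OCC(=C)[C@H]1CC[C@@]2(C)O[C@@H]2CC[C@@]3(C)O[C@@H]3CC/C(C)=C/C1=O | intermediate
8 | (1R,7R,8R,11R,12R,3E)-7,8:11,12-diepoxy-2-oxocembra-3,15(17)-dien-16-al | O=CC(=C)[C@H]1CC[C@@]2(C)O[C@@H]2CC[C@@]3(C)O[C@@H]3CC/C(C)=C/C1=O | intermediate
9 | (1R,7R,8R,11R,12R,3E)-7,8:11,12-diepoxy-2-oxocembra-3,15(17)-dien-16-oic acid | OC(=O)C(=C)[C@H]1CC[C@@]2(C)O[C@@H]2CC[C@@]3(C)O[C@@H]3CC/C(C)=C/C1=O | intermediate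
10 | (1R,7R,8R,11R,12S,3E)-7,8-epoxy-11-hydroxy-2-oxocembra-3,15(17)-dien-16,12-olide | C=C1C(=O)O[C@@]2(C)CC[C@H]1C(=O)/C=C(C)/CC[C@H]3O[C@]3(C)CC[C@H]2O | intermediate
11 | (1R,7R,8R,12S,3E)-7,8-epoxy-2,11-dioxocembra-3,15(17)-dien-16,12-olide | C=C1C(=O)O[C@@]2(C)CC[C@H]1C(=O)/C=C(C)/CC[C@H]3O[C@]3(C)CCC2=O | intermediate
12 | (1R,7R,12S,3E)-7-hydroxy-2,11-dioxocembra-3,8(19),15(17)-trien-16,12-olide | C=C1C(=O)O[C@@]2(C)CC[C@H]1C(=O)/C=C(C)/CC[C@@H](O)C(=C)CCC2=O | intermediate
13 | (1R,4S,7R,12S)-4,7-epoxy-2,11-dioxocembra-8(19),15(17)-dien-16,12-olide | C=C1C(=O)O[C@@]2(C)CC[C@H]1C(=O)C[C@]1(C)CC[C@@H](O1)C(=C)CCC2=O | intermediate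
14 | (1R,2S,4S,7R,11S,12S)-4,7-epoxy-2,11-dihydroxycembra-8(19),15(17)-dien-16,12-olide | C=C1C(=O)O[C@@]2(C)CC[C@H]1[C@@H](O)C[C@]1(C)CC[C@@H](O1)C(=C)CC[C@@H]2O | target

**Step count and risks**

Total: 7 steps. Longest linear sequence: 7 steps (1 → 14, fully linear).

Steps most likely to fail:

Step 2 (macrocyclisation). The cation may be trapped as chloride, lose its proton into conjugation, or oligomerise. The fallback sets out from aldehyde 2 (isolated after the TEMPO stage of step 1) and returns at ketone 5, making the same C1–C2 bond by allyl-metal addition instead of acylium chemistry. Ene-type chlorination of the terminal isopropylidene of 2 (HOCl from Ca(OCl)2 and solid CO2, CH2Cl2–H2O, 0 °C; the enal alkene is deactivated and the internal alkenes are slower) gives racemic (2E,6E,10E)-14-chloro-3,7,11,15-tetramethylhexadeca-2,6,10,15-tetraenal F1. CrCl2 in THF at high dilution (Nozaki–Hiyama allylation through the γ-carbon) closes the ring to racemic (3E,7E,11E)-cembra-3,7,11,15(17)-tetraen-2-ol F2, and MnO2 oxidation of this allylic alcohol gives 5.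

Step 6 (epoxide to exocyclic allylic alcohol, then ring C). The C8 radical could add transannularly to C4 of the enone, or hydrogen loss could occur from C9 instead of C19. The fallback sets out from 11 and returns at 13 by a polar route. Aqueous acid (HClO4 cat., THF–H2O, 0 °C) opens the epoxide at tertiary C8 to (1R,7R,8S,12S,3E)-7,8-dihydroxy-2,11-dioxocembra-3,15(17)-dien-16,12-olide F3, whose C7–OH adds to the enone in the same pot to give (1R,4S,7R,8S,12S)-4,7-epoxy-8-hydroxy-2,11-dioxocembr-15(17)-en-16,12-olide F4. Dehydration of its only hydroxyl (SOCl2, pyridine, −30 °C, which favours loss of a methyl hydrogen) gives 13.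

Step 7 (double reduction). The macrocycle may override the Felkin–Anh preference, most plausibly at the hindered C11 ketone. The fallback sets out from 13 and arrives at 14, replacing hydride face selectivity at C11 by an inversion with neighbouring-group participation. If the reduction gives (1R,2S,4S,7R,11R,12S)-4,7-epoxy-2,11-dihydroxycembra-8(19),15(17)-dien-16,12-olide F5, the less hindered C2–OH is silylated (TESCl, imidazole) to its 2-O-triethylsilyl ether F6. The C11–OH is then converted to the 11-triflate F7 (Tf2O, pyridine, −20 °C). Warming in wet MeCN with 2,6-di-tert-butylpyridine lets the lactone carbonyl displace the triflate with inversion, and water opens the dioxolanylium ion to the (11S)-alcohol 2-O-triethylsilyl ether F8. HF·pyridine then frees 14.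

**Further compounds**

F1 | step 2 | (2E,6E,10E)-14-chloro-3,7,11,15-tetramethylhexadeca-2,6,10,15-tetraenal (racemic) | C=C(C)C(Cl)CC/C(C)=C/CC/C(C)=C/CC/C(C)=C/C=O
F2 | step 2 | rac-(3E,7E,11E)-cembra-3,7,11,15(17)-tetraen-2-ol | CC(=C)C1CC/C(C)=C/CC/C(C)=C/CC/C(C)=C/C1O
F3 | step 6 | (1R,7R,8S,12S,3E)-7,8-dihydroxy-2,11-dioxocembra-3,15(17)-dien-16,12-olide | C=C1C(=O)O[C@@]2(C)CC[C@H]1C(=O)/C=C(C)/CC[C@@H](O)[C@@](C)(O)CCC2=O
F4 | step 6 | (1R,4S,7R,8S,12S)-4,7-epoxy-8-hydroxy-2,11-dioxocembr-15(17)-en-16,12-olide | C=C1C(=O)O[C@@]2(C)CC[C@H]1C(=O)C[C@]1(C)CC[C@@H](O1)[C@@](C)(O)CCC2=O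
F5 | step 7 | (1R,2S,4S,7R,11R,12S)-4,7-epoxy-2,11-dihydroxycembra-8(19),15(17)-dien-16,12-olide (C11 epimer of 14) | C=C1C(=O)O[C@@]2(C)CC[C@H]1[C@@H](O)C[C@]1(C)CC[C@@H](O1)C(=C)CC[C@H]2O
F6 | step 7 | 2-O-triethylsilyl ether of F5 | C=C1C(=O)O[C@@]2(C)CC[C@H]1[C@@H](O[Si](CC)(CC)CC)C[C@]1(C)CC[C@@H](O1)C(=C)CC[C@H]2O
F7 | step 7 | 11-O-trifluoromethanesulfonate of F6 | C=C1C(=O)O[C@@]2(C)CC[C@H]1[C@@H](O[Si](CC)(CC)CC)C[C@]1(C)CC[C@@H](O1)C(=C)CC[C@H]2OS(=O)(=O)C(F)(F)F
F8 | step 7 | 2-O-triethylsilyl ether of 14 (11S alcohol) | C=C1C(=O)O[C@@]2(C)CC[C@H]1[C@@H](O[Si](CC)(CC)CC)C[C@]1(C)CC[C@@H](O1)C(=C)CC[C@@H]2O
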